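The whole route hangs on one disconnection, the C12–C13 bond. With C11 and C15 as ketones, C12 is α to the C11 carbonyl and C13 is the β-carbon of the C13=C16–C15=O enone in five-membered ring D. An intramolecular Michael addition therefore closes six-membered ring C (C8, C9, C11, C12, C13, C14) across ring D and gives the bicyclo[3.2.1]octane and the C13 stereocentre in one operation. The precursor is a bis-lactone: ring A with its cis γ-lactone, the spiro δ-lactone at C10, an acetyl group on C9 and a cyclopent-2-enone spiro-fused at C8.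

Key step: step 13

Remarks on the chemistry
- Atom labels are those of ent-kaurane (C18 = methyl on C4, C19 = OCH2 on C4, C6 = carbonyl carbon on C5, C20 = OCH2 on C10, C7 = δ-lactone carbonyl on C8, C17 = exocyclic methylene). On ring A, α is the face of C19, C6 and C20; β is the face of C18, H-5 and C9.
- Assumption: a five-membered O-heterocycle fused to ring A at C4/C5 is taken to be more stable cis-fused than trans-fused, so the enolisable C5 of the bicyclic keto acetal made in step 4 settles cis (H-5 cis to C18).

Step 1
Reactants: 1 3-methylcyclohex-2-en-1-one; 2 hex-1-yne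
Product: 5 (S)-trimethylsilyl enol ether of 3-[(E)-hex-1-enyl]-3-methylcyclohexanone, via alkenylalane 3 (not isolated), via aluminium enolate 4 (not isolated)
Conditions: 2, iBu2AlH, hexane, 50 °C; then 1, Cu(O2C-2-thienyl) (10 mol %), (S,S)-Ph2P–N[CH(Me)(2-naphthyl)]2 (11 mol %), Et2O, −30 °C; then Me3SiOTf, Et3N, THF, −30 to 0 °C
Reagents that add atoms: hex-1-yne (2), CCCCC#C; trimethylsilyl triflate, C[Si](C)(C)OS(=O)(=O)C(F)(F)F
Why: Syn-hydroalumination gives the (E)-alkenylalane, and its copper-catalysed asymmetric conjugate addition to a β-methylcyclohexenone is an established way to a β-quaternary centre, the chiral phosphinamine–copper complex choosing the enone face so that C4 is formed (S) (the ligand antipode is picked for this sense), while O-silylation of the regio-defined aluminium enolate stores the C5=C10 enol for step 2.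

Step 2
Reactants: 5 (S)-silyl enol ether
Product: 6 (3S)-2-(dimethoxymethyl)-3-[(E)-hex-1-en-1-yl]-3-methylcyclohexan-1-one
Conditions: HC(OMe)3, Me3SiOTf (10 mol %), CH2Cl2, −78 °C; pyridine quench
Reagents that add atoms: trimethyl orthoformate, COC(OC)OC
Why: A Mukaiyama-type reaction of the silyl enol ether with the dimethoxycarbenium ion forms the C5–C6 bond at C5 only and gives a β-keto acetal which, unlike a β-keto ester, is not acidic enough to quench the ylide used at C10 in step 5; C5 stays epimerisable.

Step 3
Reactants: 6 β-keto acetal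
Product: 7 (1R)-2-(dimethoxymethyl)-1-methyl-3-oxocyclohexane-1-carbaldehyde
Conditions: O3, CH2Cl2, −78 °C; then PPh3, −78 to 23 °C
Reagents that add atoms: ozone, [O-][O+]=O
Why: Ozonolysis with reductive work-up cleaves the only C=C bond to the C19 aldehyde, the ketone and acetal being inert and no enol being present.

Step 4
Reactants: 7 keto aldehyde
Product: 9 (3aS,7aR)-3-methoxy-7a-methylhexahydro-2-benzofuran-4(1H)-one, via hydroxy keto acetal 8 (not isolated)
Conditions: NaBH(OAc)3, AcOH, CH2Cl2, 0 to 23 °C; then camphorsulfonic acid (10 mol %), MeOH (2 equiv), CH2Cl2, 23 to 40 °C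
Reagents that add atoms: none
Why: Triacetoxyborohydride reduces the aldehyde but not the hindered ketone (chemoselective hydride reduction), and acid-catalysed acetal exchange closes the five-membered ring between the C19 hydroxyl and C6 while C5 equilibrates through the enol to the cis-fused bicycle, which fixes H-5 cis to the C4 methyl.

Step 5
Reactants: 9 cis-fused keto acetal
Product: 10 C10–C20 spiro-epoxide of 9
Conditions: Me3S I, KN(SiMe3)2, THF, 0 °C; then 9, 0 to 23 °C
Reagents that add atoms: trimethylsulfonium iodide, C[S+](C)C.[I-]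
Why: Corey–Chaykovsky methylene transfer from the sulfonium ylide to the ketone gives the epoxide in one step; the configuration at C10 does not matter because it is erased in step 6, and C5 is no longer epimerisable once the ketone is gone.

Step 6
Reactants: 10 spiro-epoxide; 11 2,2,2-trifluoroethyl acrylate
Product: 13 spiro δ-lactone acetal (C9 β and C20 α at C10), via hydroxy trifluoroethyl ester 12 (not isolated)
Conditions: 11 (3 equiv), Cp2TiCl2 (20 mol %), Zn dust, 2,4,6-collidine·HCl, THF, 23 °C
Reagents that add atoms: 2,2,2-trifluoroethyl acrylate (11), C=CC(=O)OCC(F)(F)F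
Why: Nugent–RajanBabu opening of the epoxide by Cp2TiCl (trivalent titanium) gives the tertiary C10 radical carrying C20–O–Ti, which adds to the acrylate (radical conjugate addition) and lactonises with loss of trifluoroethanol, a known way to spiro δ-lactones; the acrylate should enter from the β face, opposite the axial C19 of the cis-fused acetal ring, so that the new quaternary C10 has C9 β and C20 α.

Step 7
Reactants: 13 spiro δ-lactone acetal
Product: 16 C8=C9 unsaturated spiro δ-lactone acetal, via C8 phenylselenide 14 (not isolated), via C8 selenoxide 15 (not isolated)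
Conditions: LiN(iPr)2, THF, −78 °C; PhSeBr; then 30% H2O2, pyridine, CH2Cl2, 0 to 23 °C
Reagents that add atoms: none
Why: α-Selenenylation of the δ-lactone enolate (C8 is the only acidic position at this stage) followed by selenoxide syn-elimination towards C9 gives the conjugated lactone.

Step 8
Reactants: 16 unsaturated lactone acetal
Product: 17 unsaturated bis-lactone (6,19-γ-lactone and 7,20-δ-lactone)
Conditions: CrO3, H2SO4, acetone–H2O, 0 °C
Reagents that add atoms: water, O
Why: Jones oxidation converts the cyclic methyl acetal through its lactol into the γ-lactone (C6 carbonyl) without touching the unsaturated δ-lactone or any stereocentre.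

Step 9
Reactants: 17 unsaturated bis-lactone; 18 ethyl vinyl ether; 19 allyl bromide
Product: 22 9-(1-ethoxyvinyl)-8-allyl bis-lactone, via lithium bis(1-ethoxyvinyl)cuprate 20 (not isolated), via lithium lactone enolate 21 (not isolated)
Conditions: 18, t-BuLi, THF, −78 to 0 °C; CuI, −40 °C; 17, −78 to −40 °C; then 19, DMPU, −78 to −20 °C
Reagents that add atoms: ethyl vinyl ether (18), C=COCC; allyl bromide (19), C=CCBr
Why: Conjugate addition of the Gilman cuprate brings the masked acetyl group to C9 on the face of C1, anti to the bulkier C5 branch of the spiro centre, which sets C9, and the lithium enolate is C-allylated at C8 trans to the new group (a centre that is re-formed in step 10).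

Step 10
Reactants: 22 ethoxyvinyl allyl lactone; 23 acrolein
Product: 25 C9-acetyl lactone with allyl and 1-hydroxyallyl groups on C8, via aldol adduct enol ether 24 (not isolated)
Conditions: LiN(iPr)2, THF, −78 °C; 23, −78 °C; NH4Cl; then 1 M HCl, THF, 0 °C
Reagents that add atoms: acrolein (23), C=CC=O; water, O
Why: The lactone enolate (the ketone is still masked, so C8–H is the accessible acidic proton) undergoes a 1,2-aldol addition to acrolein from the face opposite the C9 substituent, which makes C8 quaternary with the allyl group cis and the C15 carbinol trans to C11, and dilute acid then hydrolyses the enol ether to the methyl ketone (the C15 epimers converge in step 11).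

Step 11
Reactants: 25 hydroxy ketone
Product: 26 C8-allyl C8-acryloyl C9-acetyl bis-lactone
Conditions: Dess–Martin periodinane, NaHCO3, CH2Cl2, 0 to 23 °C
Reagents that add atoms: none
Why: Dess–Martin oxidation of the allylic alcohol gives the vinyl ketone, and because C8 is quaternary the new β-keto lactone can neither enolise nor epimerise.

Step 12
Reactants: 26 allyl vinyl ketone
Product: 27 C9-acetyl bis-lactone spiro-fused at C8 to a cyclopent-2-enone (Michael precursor)
Conditions: second-generation Grubbs catalyst (5 mol %), CH2Cl2, 40 °C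
Reagents that add atoms: none
Why: Ring-closing metathesis of the allyl and acryloyl groups on C8 releases ethylene and closes the cyclopentenone (C13=C16), a favourable five-membered closure that tolerates the electron-poor vinyl ketone.

Step 13
Reactants: 27 Michael precursor
Product: 30 bicyclo[3.2.1]octane 11,15-diketone bis-lactone, via pyrrolidine enamine of the precursor 28 (not isolated), via enamine of the bridged diketone 29 (not isolated)
Conditions: pyrrolidine (1.5 equiv), AcOH (1.5 equiv), 4 Å molecular sieves, THF, 23 to 40 °C; then AcOH–NaOAc–H2O, 23 °C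
Reagents that add atoms: none
Why: Pyrrolidine condenses with the methyl ketone on its methyl side (C9 lies between two quaternary carbons) to give enamine 28, whose nucleophilic carbon C12 adds to the enone β-carbon C13; proton transfer gives enamine 29 and buffered hydrolysis returns the C11 ketone. The closest known reaction type is the Stork-enamine intramolecular Michael addition of a ketone to a cycloalkenone, which gives bridged bicyclo[3.2.1]octanediones. Ring C (C8, C9, C11, C12, C13, C14) closes in a 6-exo-trig mode, the C13=C16 bond lying outside the new ring. The only new stereocentre, C13, is controlled by the spiro centre C8, because the C9–C11–C12 arm can reach C13 only on the enone face that carries C9. The step needs regioselective enamine formation and chemoselectivity over the β-keto lactone; the hindered C9, the non-enolisable quaternary C8 and the pyrrolidinium acetate buffer should secure both, and a C9 epimer formed reversibly cannot cyclise.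

Step 14
Reactants: 30 bridged diketone
Product: 31 11-hydroxy 15-ketone (equatorial 11-OH, anti to the C15–C16 bridge)
Conditions: NaBH4 (1 equiv of hydride), MeOH–CH2Cl2, −78 to −40 °C
Reagents that add atoms: none
Why: Borohydride reduction should take the cyclohexanone C11 faster than the cyclopentanone C15, which is flanked by the quaternary C8, and deliver hydride axially from the side of the C15–C16 bridge because the other face is blocked by the axial C9–C10 bond, giving the equatorial alcohol of the target.

Step 15
Reactants: 31 hydroxy ketone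
Product: 34 16-methylene 15-ketone with free 11-OH, via Mannich base 32 (not isolated), via ammonium iodide 33 (not isolated)
Conditions: LiN(SiMe3)2 (2.5 equiv), THF, −78 °C; Me2N=CH2 I, −78 to 0 °C; MeI, CH2Cl2, 23 °C; aq. NaHCO3, 23 °C
Reagents that add atoms: dimethylmethyleneiminium iodide, C=[N+](C)C.[I-]
Why: The dianion (C11 alkoxide plus the only possible ketone enolate, at C16) is aminomethylated by the iminium salt (Mannich reaction), and quaternisation followed by Hofmann-type elimination installs the C16=C17 methylene, while C8 and C13 cannot epimerise.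

Step 16
Reactants: 34 hydroxy enone
Product: 35 guidongnin
Conditions: NaBH4, CeCl3·7H2O, MeOH, −78 to 0 °C
Reagents that add atoms: none
Why: Luche reduction gives 1,2-reduction of the enone with hydride arriving on the exo face of ring D, away from the three-carbon bridge C9–C11–C12, so that the C15 hydroxyl points towards that bridge as in the target.

Compound list
1 | 3-methylcyclohex-2-en-1-one | CC1=CC(=O)CCC1 | starting material
2 | hex-1-yne | CCCCC#C | starting material
3 | (E)-hex-1-enyl(diisobutyl)aluminium | CCCC/C=C/[Al](CC(C)C)CC(C)C | intermediate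
4 | diisobutylaluminium enolate of (R)-3-[(E)-hex-1-enyl]-3-methylcyclohexanone (C5=C10 enolate) | C[C@@]1(/C=C/CCCC)CCCC(O[Al](CC(C)C)CC(C)C)=C1 | intermediate
5 | (S)-trimethyl({3-methyl-3-[(E)-hex-1-en-1-yl]cyclohex-1-en-1-yl}oxy)silane | C[C@@]1(/C=C/CCCC)CCCC(O[Si](C)(C)C)=C1 | intermediate
6 | (3S)-2-(dimethoxymethyl)-3-[(E)-hex-1-en-1-yl]-3-methylcyclohexan-1-one (both C2 epimers) | C[C@@]1(/C=C/CCCC)CCCC(=O)C1C(OC)OC | intermediate
7 | (1R)-2-(dimethoxymethyl)-1-methyl-3-oxocyclohexane-1-carbaldehyde (both C2 epimers) | C[C@@]1(C=O)CCCC(=O)C1C(OC)OC | intermediate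
8 | (3R)-2-(dimethoxymethyl)-3-(hydroxymethyl)-3-methylcyclohexan-1-one | C[C@@]1(CO)CCCC(=O)C1C(OC)OC | intermediate
9 | (3aS,7aR)-3-methoxy-7a-methylhexahydro-2-benzofuran-4(1H)-one, cis-fused (H-5 and C18 β; both anomers at C6) | C[C@]12COC(OC)[C@H]1C(=O)CCC2 | intermediate
10 | spiro-epoxide of 9: C10–C20 oxirane in place of the ketone (either C10 configuration), cis-fused acetal retained | C[C@]12COC(OC)[C@H]1C3(CO3)CCC2 | intermediate
11 | 2,2,2-trifluoroethyl acrylate | C=CC(=O)OCC(F)(F)F | starting material
12 | hydroxy ester: C10 bears CH2OH (C20, α) and CH2CH2CO2CH2CF3 (C9, β) on the cis-fused ring A acetal | OC[C@@]1(CCC(=O)OCC(F)(F)F)CCC[C@@]2(C)COC(OC)[C@H]21 | intermediate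
13 | spiro δ-lactone (C20–O–C7(=O)–C8H2–C9H2) at C10, C9 β and C20 α, on the cis-fused C6 methyl acetal of ring A | O=C1CC[C@]2(CO1)CCC[C@@]3(C)COC(OC)[C@H]32 | intermediate
14 | C8 phenylselenide of 13 | O=C1C([Se]c4ccccc4)C[C@]2(CO1)CCC[C@@]3(C)COC(OC)[C@H]32 | intermediate
15 | C8 phenylselenoxide of 13 | O=C1C([Se](=O)c4ccccc4)C[C@]2(CO1)CCC[C@@]3(C)COC(OC)[C@H]32 | intermediate
16 | C8=C9 unsaturated spiro δ-lactone on the ring A methyl acetal | O=C1C=C[C@]2(CO1)CCC[C@@]3(C)COC(OC)[C@H]32 | intermediate
17 | unsaturated bis-lactone: cis 6,19-γ-lactone on ring A, spiro 7,20-δ-lactone with C8=C9 | O=C1C=C[C@]2(CO1)CCC[C@@]3(C)COC(=O)[C@H]32 | intermediate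
18 | ethyl vinyl ether | C=COCC | starting material
19 | allyl bromide | C=CCBr | starting material
20 | lithium bis(1-ethoxyvinyl)cuprate, LiCu[C(OEt)=CH2]2 | [Li+].C=C(OCC)[Cu-]C(=C)OCC | intermediate
21 | lithium enolate (C7–OLi, C7=C8) of the δ-lactone carrying 1-ethoxyvinyl on C9 (cis to C1) | C=C(OCC)[C@H]1[C@@]2(CCC[C@@]3(C)COC(=O)[C@H]32)COC(O[Li])=C1 | intermediate
22 | bis-lactone with 1-ethoxyvinyl on C9 (cis to C1, anti to C5) and allyl on C8 trans to it | C=C(OCC)[C@H]1[C@@]2(CCC[C@@]3(C)COC(=O)[C@H]32)COC(=O)[C@@H]1CC=C | intermediate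
23 | acrolein | C=CC=O | starting material
24 | aldol adduct: C8 quaternary, allyl cis and CH(OH)CH=CH2 trans to the C9 1-ethoxyvinyl group (both C15 epimers) | C=C(OCC)[C@H]1[C@@]2(CCC[C@@]3(C)COC(=O)[C@H]32)COC(=O)[C@]1(CC=C)C(O)C=C | intermediate
25 | as 24 with the C9 substituent hydrolysed to acetyl | CC(=O)[C@H]1[C@@]2(CCC[C@@]3(C)COC(=O)[C@H]32)COC(=O)[C@]1(CC=C)C(O)C=C | intermediate
26 | C9-acetyl bis-lactone with allyl (cis to acetyl) and acryloyl (trans) on C8 | CC(=O)[C@H]1[C@@]2(CCC[C@@]3(C)COC(=O)[C@H]32)COC(=O)[C@]1(CC=C)C(=O)C=C | intermediate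
27 | C9-acetyl bis-lactone spiro-fused at C8 to cyclopent-2-enone (C14 cis, C15 trans to the acetyl group) | CC(=O)[C@H]3[C@@]4(CCC[C@@]5(C)COC(=O)[C@H]54)COC(=O)[C@]3(CC=C1)C1=O | intermediate
28 | pyrrolidine enamine of 27 (C11=C12) | C=C(N6CCCC6)[C@H]3[C@@]4(CCC[C@@]5(C)COC(=O)[C@H]54)COC(=O)[C@]3(CC=C1)C1=O | intermediate
29 | pyrrolidine enamine (C11=C12) of diketone 30 | C1[C@@H]2C=C(N6CCCC6)[C@H]3[C@@]4(CCC[C@@]5(C)COC(=O)[C@H]54)COC(=O)[C@]3(C2)C1=O | intermediate
30 | bicyclo[3.2.1]octane 11,15-diketone with both lactones | C1[C@@H]2CC(=O)[C@H]3[C@@]4(CCC[C@@]5(C)COC(=O)[C@H]54)COC(=O)[C@]3(C2)C1=O | intermediate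
31 | 11-hydroxy 15-ketone, 11-OH equatorial on ring C and anti to the C15–C16 bridge | C1[C@@H]2C[C@@H](O)[C@H]3[C@@]4(CCC[C@@]5(C)COC(=O)[C@H]54)COC(=O)[C@]3(C2)C1=O | intermediate
32 | 16-(dimethylaminomethyl) derivative of 31 (either C16 epimer) | CN(C)CC1[C@@H]2C[C@@H](O)[C@H]3[C@@]4(CCC[C@@]5(C)COC(=O)[C@H]54)COC(=O)[C@]3(C2)C1=O | intermediate
33 | trimethylammonium iodide from 32 | C[N+](C)(C)CC1[C@@H]2C[C@@H](O)[C@H]3[C@@]4(CCC[C@@]5(C)COC(=O)[C@H]54)COC(=O)[C@]3(C2)C1=O.[I-] | intermediate
34 | 16-methylene 15-ketone with free equatorial 11-OH | C=C1[C@@H]2C[C@@H](O)[C@H]3[C@@]4(CCC[C@@]5(C)COC(=O)[C@H]54)COC(=O)[C@]3(C2)C1=O | intermediate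
35 | guidongnin | C=C1[C@@H]2C[C@@H](O)[C@H]3[C@@]4(CCC[C@@]5(C)COC(=O)[C@H]54)COC(=O)[C@]3(C2)[C@@H]1O | target

Total step count: 16. Longest linear sequence: 16 steps (from 1 to 35; all other building blocks are bought).

Steps most likely to fail

Step 13. Pyrrolidine may open the β-keto lactone by aminolysis or retro-Claisen cleavage, or C9 may epimerise faster than the ring closes. The fallback sets out from 27 and returns at 30, and it forms the same C12–C13 bond without a nucleophilic amine. Me3SiOTf and Et3N in CH2Cl2 at −78 °C should convert the methyl ketone on its unhindered side into the trimethylsilyl enol ether F1. A further catalytic charge of Me3SiOTf at −78 to −40 °C then activates the enone for an intramolecular Mukaiyama–Michael addition to the bridged C15 silyl enol ether F2. Dilute HCl in THF hydrolyses this to diketone 30.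

Step 6. The acrylate may add to the C10 radical from the α face or with little preference, or the titanium-bound radical may lose a β-hydrogen to give an allylic alcohol.

Step 14. Hydride may attack the C15 ketone as fast as the C11 ketone, so that chemoselectivity is lost. The fallback sets out from 30 and returns at 35. The less hindered C11 ketone is protected selectively as its dioxolane F3 with (Me3SiOCH2)2 and catalytic Me3SiOTf at −78 °C. C16 is then methylenated as in step 15, through the Mannich base F4 and its methiodide F5, to the enone ketal F6. Pyridinium tosylate in wet acetone frees the C11 ketone to give the keto enone F7. A single Luche reduction (NaBH4, CeCl3·7H2O, MeOH) then reduces both carbonyl groups, C11 axially and C15 from the exo face, to give 35.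

Further compounds
F1 | step 13 | trimethylsilyl enol ether of 27 on the methyl side (C11–OSiMe3, C11=C12) | C=C(O[Si](C)(C)C)[C@H]3[C@@]4(CCC[C@@]5(C)COC(=O)[C@H]54)COC(=O)[C@]3(CC=C1)C1=O
F2 | step 13 | C15 trimethylsilyl enol ether (C15=C16) of diketone 30 | C1(=C[C@@H]2CC(=O)[C@H]3[C@@]4(CCC[C@@]5(C)COC(=O)[C@H]54)COC(=O)[C@@]31C2)O[Si](C)(C)C
F3 | step 14 | C11 ethylene ketal of diketone 30 | C1[C@@H]2CC7(OCCO7)[C@H]3[C@@]4(CCC[C@@]5(C)COC(=O)[C@H]54)COC(=O)[C@]3(C2)C1=O
F4 | step 14 | 16-(dimethylaminomethyl) derivative of F3 | CN(C)CC1[C@@H]2CC7(OCCO7)[C@H]3[C@@]4(CCC[C@@]5(C)COC(=O)[C@H]54)COC(=O)[C@]3(C2)C1=O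
F5 | step 14 | trimethylammonium iodide from F4 | C[N+](C)(C)CC1[C@@H]2CC7(OCCO7)[C@H]3[C@@]4(CCC[C@@]5(C)COC(=O)[C@H]54)COC(=O)[C@]3(C2)C1=O.[I-]
F6 | step 14 | 16-methylene 15-ketone with C11 ethylene ketal | C=C1[C@@H]2CC7(OCCO7)[C@H]3[C@@]4(CCC[C@@]5(C)COC(=O)[C@H]54)COC(=O)[C@]3(C2)C1=O
F7 | step 14 | 16-methylene 11,15-diketone | C=C1[C@@H]2CC(=O)[C@H]3[C@@]4(CCC[C@@]5(C)COC(=O)[C@H]54)COC(=O)[C@]3(C2)C1=O
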